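I started from the substrate left over at 40.0 min: 88.8 % in Monday's run and 59.9 % in Thursday's.

| flask | substrate | reagent | free catalyst | added ligand | remark | time |
|---|---|---|---|---|---|---|
| Monday's | 0.20 M | 0.50 equiv | 0.32 mol% | 1.5 mM | run made earlier |  |
| Thursday's | 0.20 M | 2.1 equiv | 0.32 mol% | 1.5 mM | run made earlier |  |
| violet | 0.20 M | 0.900 equiv | 0.32 mol% | 1.5 mM |  | 80 min |
| grey | 0.20 M | 2.70 equiv | 0.32 mol% | 1.5 mM |  | 80 min |

| run | time / min | catalyst intermediate B / % | substrate / % | target / % | side product / % |
|---|---|---|---|---|---|
| Monday's | 5.00 | 0 | 98.8 | 1.7 | 0.3 |
| Monday's | 15.0 | 1.5 | 95.4 | 3.3 | 0.9 |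
| Monday's | 25.0 | 0.2 | 93.5 | 4.9 | 1.7 |
| Monday's | 40.0 | 0.8 | 88.8 | 6.6 | 4.4 |
| Thursday's | 3.00 | 0.4 | 95.3 | 4.5 | 0 |
| Thursday's | 8.00 | 0.1 | 89.7 | 8.8 | 1.2 |
| Thursday's | 15.0 | 0.4 | 83.4 | 13.8 | 2.0 |
| Thursday's | 40.0 | 0 | 59.9 | 25.1 | 12.4 |

(readings scatter by 0.5 percentage points)

- percentages count the substrate that a species holds: one side product counts as two
- the earlier runs were read with a standard deviation of 0.5 percentage points

1. which of these there is most of at the end, counted by the substrate in it, violet (substrate / side product / catalyst intermediate B / target)
2. which of these there is most of at the end, counted by the substrate in it, grey (substrate / side product / catalyst intermediate B / target)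
3. amount of the one of these that there is most of at the end, in percent of the substrate charged, violet
4. amount of the one of these that there is most of at the end, in percent of the substrate charged, grey

I divided the logarithm of charged over left by the equivalents of reagent and the time. That gave 0.00594 min⁻¹ for Monday's run and 0.00610 min⁻¹ for Thursday's, nearly the same despite the different reagent charges. Their mean, 0.00602 min⁻¹ for each equivalent, is my pseudo-first-order loss constant per equivalent of reagent.

Carried to 80 min, it gave 64.8 % of the substrate left in violet, more than everything else together, and 27.2 % in grey. So grey's answer hung on how its lost substrate divided. Thursday's side product held 30.9 % of the substrate lost by 40.0 min, which put grey's target at 50.3 %.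

That share was the weak link, for it averaged over the whole of Thursday's run. Between 15.0 min and 40.0 min, side product gained 44.3 % of the substrate lost, more than that average. I took grey to follow Thursday's run down to its last substrate reading and applied this later share to the loss below it, which gave side product 26.9 % and target 45.9 %, by my estimate more than either other species in grey.

The forecast gave violet substrate at 67 % (61 % to 72 %) and grey target at 41 % (35 % to 46 %), noting that “Side product appears to accelerate as target builds”. My grey target stood higher.

The flask gives violet substrate at 64.1 % and grey target at 46.9 %.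

    substrate + target → side product (k = 4.30 M⁻¹ h⁻¹)
    substrate + free catalyst ⇌ idle complex B, settled at all times (K = 1.70 M⁻¹)
    reagent + free catalyst ⇌ catalyst intermediate A (K = 2.40 M⁻¹, k = 2100 M⁻¹ h⁻¹)
    catalyst intermediate B → free catalyst + target (k = 12000 h⁻¹)
    free catalyst + added ligand ⇌ idle complex A (K = 2000 M⁻¹, k = 16000 M⁻¹ h⁻¹)
    substrate + catalyst intermediate A → catalyst intermediate B (k = 11000 M⁻¹ h⁻¹)

Read back, grey's substrate of 21.8 % gives a constant of 0.00705 min⁻¹, above mine. The gap between grey's substrate and violet's is due to the difference in equivalents of reagent: with violet's charge, grey's substrate stands at 64.1 % instead of 21.8 %. In a neighbour of violet with 0.8 mol% of free catalyst, scaling the constant with the loading gives 33.8 % of the substrate left. The computed flask leaves 28.0 %.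

Readings and results were computed for substances that don't exist; the scatter is artificial.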